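## Retrosynthetic overview

1. Target ⇐ removal of three silyl groups from the fully protected dihydropyran (last step).
2. Dihydropyran (the only ring built; the arene comes from catechol) ⇐ O1–C6 oxa-Michael addition to methyl propiolate, then C4–C5 closure by a palladium C–H conjugate addition, on an acyclic δ-hydroxy (E)-enoate.
3. δ-Hydroxy enoate ⇐ cross-metathesis of a 2-vinyl-1,3-diol mono-silyl ether with the acrylate of bis-silylated hydroxytyrosol (catechol + oxirane + acryloyl chloride).
4. Me–CH(O)–CH(vinyl)–CH2O stereodiad (C2 and C3 of the target) ⇐ key step: stereospecific 1,2-vinyl shift (semipinacol rearrangement) of an erythro epoxy silyl ether ⇐ Sharpless kinetic-resolution epoxidation of hexa-1,4-dien-3-ol (crotonaldehyde + vinyl Grignard).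

Assumption: the SMILES is read as the (2S,3R,4S) isomer (pyran numbering O1, C2–Me, C3–CH2OH, C4–CH2CO2R, C5–CO2Me); carbon building blocks are numbered as starting materials, and protecting and oxidising agents are treated as reagents.

## Route

Step 1
Reactants: 1 (2E)-but-2-enal; 2 ethenylmagnesium bromide
Product: 3 rac-(4E)-hexa-1,4-dien-3-ol
Conditions: THF, −78 → 0 °C; aq. NH4Cl
Reagents that add atoms: none
Why: 1,2-Grignard addition of a vinyl nucleophile to an enal is fast and clean at low temperature, and the racemic carbinol needs no control because it is resolved in step 2 and its carbon later becomes CH2OH.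

Step 2
Reactants: 3 rac-(4E)-hexa-1,4-dien-3-ol
Product: 4 (1S)-1-[(2S,3S)-3-methyloxiran-2-yl]prop-2-en-1-ol
Conditions: Ti(OiPr)4 (10 mol %), L-(+)-diisopropyl tartrate (15 mol %), t-BuOOH (0.55 equiv), 4 Å MS, CH2Cl2, −20 °C
Reagents that add atoms: tert-butyl hydroperoxide, CC(C)(C)OO
Why: Sharpless kinetic-resolution epoxidation, in which the (3S)-alcohol is epoxidised fast on its more substituted (E)-propenyl group from the face set by L-(+)-tartrate to give the erythro (2S,3S)-epoxide (this fixes C2 of the target), while the (3R)-alcohol is left behind (yield therefore at most 50 %).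

Step 3
Reactants: 4 (1S)-1-[(2S,3S)-3-methyloxiran-2-yl]prop-2-en-1-ol
Product: 7 (2R,3S)-2-ethenyl-3-[(triethylsilyl)oxy]butan-1-ol, via epoxy silyl ether 5 (not isolated), via siloxy aldehyde 6 (not isolated)
Conditions: TESCl, imidazole, CH2Cl2, 0 °C, filter; MeAl(OAr)2 (Ar = 4-bromo-2,6-di-tert-butylphenyl; MABR, 20 mol %), CH2Cl2, −78 °C; then NaBH4, EtOH, −78 → −20 °C; pH 7 buffer
Reagents that add atoms: chlorotriethylsilane, CC[Si](Cl)(CC)CC
Why: Semipinacol rearrangement of an epoxy silyl ether (Maruoka–Yamamoto / Suzuki–Tsuchihashi type), in which the aluminium Lewis acid opens the epoxide at the carbon next to the silyloxy carbinol, the vinyl group shifts 1,2 antiperiplanar to the breaking C–O bond with inversion (this sets C3 of the target anti to the untouched C–O stereocentre), the silyl group passes to the new alkoxide, and cold borohydride reduces the epimerisable α-vinyl aldehyde at once.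

Step 4
Reactants: 7 (2R,3S)-2-ethenyl-3-[(triethylsilyl)oxy]butan-1-ol
Product: 9 (2S,3R)-3-({[tert-butyl(diphenyl)silyl]oxy}methyl)pent-4-en-2-ol, via bis-silyl ether 8 (not isolated)
Conditions: TBDPSCl, imidazole, CH2Cl2, 23 °C; aqueous wash; then PPTS (10 mol %), MeOH, 23 °C
Reagents that add atoms: tert-butyl(chloro)diphenylsilane, CC(C)(C)[Si](Cl)(c1ccccc1)c1ccccc1
Why: Standard silyl ether chemistry, in which the only free (primary) hydroxyl is silylated and the far more acid-labile secondary TES ether is then methanolysed selectively, so no stereocentre is touched.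

Step 5
Reactants: 10 benzene-1,2-diol
Product: 11 4-bromobenzene-1,2-diol
Conditions: NBS (1.0 equiv), HBF4·OEt2 (1.1 equiv), MeCN, −30 → 23 °C
Reagents that add atoms: N-bromosuccinimide, BrN1C(=O)CCC1=O
Why: Acid-activated electrophilic aromatic bromination goes para to one hydroxyl and stops at the monobromide.

Step 6
Reactants: 11 4-bromobenzene-1,2-diol
Product: 12 [(4-bromo-1,2-phenylene)bis(oxy)]bis[tert-butyl(dimethyl)silane]
Conditions: TBSCl (2.4 equiv), imidazole, DMF, 23 °C
Reagents that add atoms: tert-butyl(chloro)dimethylsilane, CC(C)(C)[Si](C)(C)Cl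
Why: Imidazole-promoted silylation (Corey protocol) protects both phenols as fluoride-labile ethers that tolerate organolithium, ruthenium and palladium steps.

Step 7
Reactants: 12 [(4-bromo-1,2-phenylene)bis(oxy)]bis[tert-butyl(dimethyl)silane]; 13 oxirane; 14 prop-2-enoyl chloride
Product: 17 2-{3,4-bis[(tert-butyldimethylsilyl)oxy]phenyl}ethyl prop-2-enoate, via aryllithium 15 (not isolated), via lithium alkoxide 16 (not isolated)
Conditions: n-BuLi (1.05 equiv), THF, −78 °C; 13 (1.5 equiv), −78 → 0 °C; then 14 (1.3 equiv), −78 → 0 °C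
Reagents that add atoms: none
Why: Bromine–lithium exchange, SN2 opening of oxirane by the aryllithium and O-acylation of the resulting lithium alkoxide run in one flask, and no retro-Brook shift occurs because neither silyl ether is ortho to lithium.

Step 8
Reactants: 9 (2S,3R)-3-({[tert-butyl(diphenyl)silyl]oxy}methyl)pent-4-en-2-ol; 17 2-{3,4-bis[(tert-butyldimethylsilyl)oxy]phenyl}ethyl prop-2-enoate
Product: 18 2-{3,4-bis[(tert-butyldimethylsilyl)oxy]phenyl}ethyl (2E,4R,5S)-4-({[tert-butyl(diphenyl)silyl]oxy}methyl)-5-hydroxyhex-2-enoate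
Conditions: 17 (2 equiv), second-generation Hoveyda–Grubbs catalyst [RuCl2(SIMes)(=CH–C6H4-2-OiPr)] (5 mol %), CH2Cl2, 40 °C
Reagents that add atoms: none
Why: Olefin cross-metathesis of a terminal alkene with an acrylate is selective for the (E)-cross product because acrylates homodimerise slowly, and the neutral conditions leave the allylic stereocentre and the free hydroxyl untouched.

Step 9
Reactants: 18 2-{3,4-bis[(tert-butyldimethylsilyl)oxy]phenyl}ethyl (2E,4R,5S)-4-({[tert-butyl(diphenyl)silyl]oxy}methyl)-5-hydroxyhex-2-enoate; 19 methyl prop-2-ynoate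
Product: 21 methyl (2S,3R,4S)-4-[2-(2-{3,4-bis[(tert-butyldimethylsilyl)oxy]phenyl}ethoxy)-2-oxoethyl]-3-({[tert-butyl(diphenyl)silyl]oxy}methyl)-2-methyl-3,4-dihydro-2H-pyran-5-carboxylate, via alkoxyacrylate 20 (not isolated)
Conditions: 19 (1.5 equiv), PMe3 (10 mol %), CH2Cl2, 0 → 23 °C; evaporate (PMe3 and excess 19 are volatile); then Pd(OCOCF3)2 (10 mol %), 2,2′-bipyridine (12 mol %), AcOH (5 equiv), ClCH2CH2Cl, 60 °C
Reagents that add atoms: none
Why: Proposed new method: a one-flask oxa-Michael / C–H conjugate-addition annulation. Phosphine-catalysed hydroalkoxylation (known) gives the (E)-β-alkoxyacrylate 20; its α-carbon (C5) is the most nucleophilic carbon in the molecule and is palladated by electrophilic divalent palladium cis to the ether oxygen; the vinylpalladium inserts the tethered (E)-enoate 6-exo through the half-chair that places the C3 CH2OSi group and the new side chain trans (the cis arrangements suffer either A(1,2) strain against the C5 ester or a 1,3-diaxial methyl/side-chain contact), which sets C4; the bipyridine-ligated palladium enolate is then protonated by AcOH instead of undergoing β-hydride elimination, so palladium stays divalent and no oxidant is needed. The closest known reaction types are C–H alkenylation of chromones and enaminones at the same kind of carbon by divalent palladium, bipyridine–palladium conjugate additions of boronic acids to enoates that end in enolate protonolysis, and Fujiwara hydroarylation.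

Step 10
Reactants: 21 methyl (2S,3R,4S)-4-[2-(2-{3,4-bis[(tert-butyldimethylsilyl)oxy]phenyl}ethoxy)-2-oxoethyl]-3-({[tert-butyl(diphenyl)silyl]oxy}methyl)-2-methyl-3,4-dihydro-2H-pyran-5-carboxylate
Product: 22 methyl (2S,3R,4S)-4-{2-[2-(3,4-dihydroxyphenyl)ethoxy]-2-oxoethyl}-3-(hydroxymethyl)-2-methyl-3,4-dihydro-2H-pyran-5-carboxylate
Conditions: HF·pyridine, pyridine, THF, 0 → 23 °C
Reagents that add atoms: none
Why: Buffered fluoride desilylation cleaves the two aryl TBS ethers and the primary TBDPS ether under weakly acidic conditions that leave the vinylogous carbonate, both esters and all three stereocentres untouched.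

## Compound list

1 | (2E)-but-2-enal (crotonaldehyde) | C/C=C/C=O | starting material
2 | ethenylmagnesium bromide (vinylmagnesium bromide) | C=C[Mg]Br | starting material
3 | rac-(4E)-hexa-1,4-dien-3-ol | C=CC(O)/C=C/C | intermediate
4 | (1S)-1-[(2S,3S)-3-methyloxiran-2-yl]prop-2-en-1-ol | C=C[C@H](O)[C@@H]1O[C@H]1C | intermediate
5 | triethyl{[(1S)-1-[(2R,3S)-3-methyloxiran-2-yl]prop-2-en-1-yl]oxy}silane | C=C[C@H](O[Si](CC)(CC)CC)[C@@H]1O[C@H]1C | intermediate
6 | (2S,3S)-2-ethenyl-3-[(triethylsilyl)oxy]butanal | CC[Si](CC)(CC)O[C@@H](C)[C@@H](C=O)C=C | intermediate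
7 | (2R,3S)-2-ethenyl-3-[(triethylsilyl)oxy]butan-1-ol | CC[Si](CC)(CC)O[C@@H](C)[C@@H](CO)C=C | intermediate
8 | tert-butyl{[(2R,3S)-2-ethenyl-3-[(triethylsilyl)oxy]butyl]oxy}diphenylsilane | CC[Si](CC)(CC)O[C@@H](C)[C@@H](CO[Si](c1ccccc1)(c1ccccc1)C(C)(C)C)C=C | intermediate
9 | (2S,3R)-3-({[tert-butyl(diphenyl)silyl]oxy}methyl)pent-4-en-2-ol | O[C@@H](C)[C@@H](CO[Si](c1ccccc1)(c1ccccc1)C(C)(C)C)C=C | intermediate
10 | benzene-1,2-diol (catechol) | Oc1ccccc1O | starting material
11 | 4-bromobenzene-1,2-diol | Oc1ccc(Br)cc1O | intermediate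
12 | [(4-bromo-1,2-phenylene)bis(oxy)]bis[tert-butyl(dimethyl)silane] | CC(C)(C)[Si](C)(C)Oc1ccc(Br)cc1O[Si](C)(C)C(C)(C)C | intermediate
13 | oxirane | C1CO1 | starting material
14 | prop-2-enoyl chloride | C=CC(=O)Cl | starting material
15 | {3,4-bis[(tert-butyldimethylsilyl)oxy]phenyl}lithium | [Li]c1ccc(O[Si](C)(C)C(C)(C)C)c(O[Si](C)(C)C(C)(C)C)c1 | intermediate
16 | lithium 2-{3,4-bis[(tert-butyldimethylsilyl)oxy]phenyl}ethan-1-olate | [Li+].[O-]CCc1ccc(O[Si](C)(C)C(C)(C)C)c(O[Si](C)(C)C(C)(C)C)c1 | intermediate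
17 | 2-{3,4-bis[(tert-butyldimethylsilyl)oxy]phenyl}ethyl prop-2-enoate | C=CC(=O)OCCc1ccc(O[Si](C)(C)C(C)(C)C)c(O[Si](C)(C)C(C)(C)C)c1 | intermediate
18 | 2-{3,4-bis[(tert-butyldimethylsilyl)oxy]phenyl}ethyl (2E,4R,5S)-4-({[tert-butyl(diphenyl)silyl]oxy}methyl)-5-hydroxyhex-2-enoate | O[C@@H](C)[C@@H](CO[Si](c1ccccc1)(c1ccccc1)C(C)(C)C)/C=C/C(=O)OCCc1ccc(O[Si](C)(C)C(C)(C)C)c(O[Si](C)(C)C(C)(C)C)c1 | intermediate
19 | methyl prop-2-ynoate (methyl propiolate) | C#CC(=O)OC | starting material
20 | 2-{3,4-bis[(tert-butyldimethylsilyl)oxy]phenyl}ethyl (2E,4R,5S)-4-({[tert-butyl(diphenyl)silyl]oxy}methyl)-5-{[(1E)-3-methoxy-3-oxoprop-1-en-1-yl]oxy}hex-2-enoate | COC(=O)/C=C/O[C@@H](C)[C@@H](CO[Si](c1ccccc1)(c1ccccc1)C(C)(C)C)/C=C/C(=O)OCCc1ccc(O[Si](C)(C)C(C)(C)C)c(O[Si](C)(C)C(C)(C)C)c1 | intermediate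
21 | methyl (2S,3R,4S)-4-[2-(2-{3,4-bis[(tert-butyldimethylsilyl)oxy]phenyl}ethoxy)-2-oxoethyl]-3-({[tert-butyl(diphenyl)silyl]oxy}methyl)-2-methyl-3,4-dihydro-2H-pyran-5-carboxylate | COC(=O)C1=CO[C@@H](C)[C@@H](CO[Si](c2ccccc2)(c2ccccc2)C(C)(C)C)[C@@H]1CC(=O)OCCc1ccc(O[Si](C)(C)C(C)(C)C)c(O[Si](C)(C)C(C)(C)C)c1 | intermediate
22 | methyl (2S,3R,4S)-4-{2-[2-(3,4-dihydroxyphenyl)ethoxy]-2-oxoethyl}-3-(hydroxymethyl)-2-methyl-3,4-dihydro-2H-pyran-5-carboxylate | COC(=O)C1=CO[C@@H](C)[C@@H](CO)[C@@H]1CC(=O)OCCc1ccc(O)c(O)c1 | target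

## Step count and risk

Total steps: 10. Longest linear sequence: 7 (steps 1–4, 8–10); the aryl branch (steps 5–7) joins at step 8.

The three steps most likely to fail:

1. Step 9, the proposed new annulation. The risks are no C–H palladation at C5, β-hydride elimination instead of protonolysis, and partial loss of silyl groups. The fallback uses known chemistry, sets out from 18 and comes back at 21. Compound 18 is added to 19 under PMe3 catalysis and the alkoxyacrylate 20 is isolated. α-Iodination (N-iodosuccinimide, AcOH, then Et3N) gives 2-{3,4-bis[(tert-butyldimethylsilyl)oxy]phenyl}ethyl (2E,4R,5S)-4-({[tert-butyl(diphenyl)silyl]oxy}methyl)-5-{[(1Z)-2-iodo-3-methoxy-3-oxoprop-1-en-1-yl]oxy}hex-2-enoate F1, the same kind of α-iodo-β-alkoxyacrylate that is used as a coupling partner for β-methoxyacrylates. An intramolecular reductive Heck cyclisation (Pd(OAc)2, PPh3, HCO2Na, DMF, 60 °C) then closes C4–C5 and gives 21: zerovalent palladium inserts into the C–I bond, 6-exo carbopalladation of the enoate follows, and formate reduces the palladium enolate.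

2. Step 3, the telescoped 1,2-vinyl shift. The risks are hydride instead of vinyl migration, isomerisation or epimerisation of the α-vinyl aldehyde 6 before it is reduced, and silyl migration in 7. The fallback avoids a rearrangement, sets out from 1 (and uses 2) and comes back at 9. Luche reduction of 1 (NaBH4, CeCl3·7H2O, MeOH) gives (2E)-but-2-en-1-ol F2. Sharpless epoxidation (Ti(OiPr)4, L-(+)-diethyl tartrate, t-BuOOH, CH2Cl2, −20 °C) gives [(2S,3S)-3-methyloxiran-2-yl]methanol F3. CuI-catalysed SN2 opening at C-2 by 2 (THF, −40 °C, inversion; NaIO4 wash to destroy the minor 1,2-diol regioisomer) gives (2R,3S)-2-ethenylbutane-1,3-diol F4. Primary-selective silylation (TBDPSCl, imidazole, CH2Cl2, 0 °C) gives 9.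

3. Step 8, the cross-metathesis. The risks are slow reaction at the branched allylic position, catalyst decay and acrylate dimer. The fallback replaces metathesis by ozonolysis and olefination, sets out from 9 and 16 and comes back at 18. Ozonolysis of 9 (O3, CH2Cl2/MeOH, −78 °C; Me2S) gives (2R,3S)-2-({[tert-butyl(diphenyl)silyl]oxy}methyl)-3-hydroxybutanal F5. The alkoxide 16 is acylated with (diethoxyphosphoryl)acetyl chloride in place of 14 to give 2-{3,4-bis[(tert-butyldimethylsilyl)oxy]phenyl}ethyl (diethoxyphosphoryl)acetate F6. Masamune–Roush Horner–Wadsworth–Emmons olefination of F5 with F6 (LiCl, iPr2NEt, MeCN, 0 °C) gives the (E)-enoate 18.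

## Further compounds

F1 | step 9 | 2-{3,4-bis[(tert-butyldimethylsilyl)oxy]phenyl}ethyl (2E,4R,5S)-4-({[tert-butyl(diphenyl)silyl]oxy}methyl)-5-{[(1Z)-2-iodo-3-methoxy-3-oxoprop-1-en-1-yl]oxy}hex-2-enoate | COC(=O)/C(I)=C/O[C@@H](C)[C@@H](CO[Si](c1ccccc1)(c1ccccc1)C(C)(C)C)/C=C/C(=O)OCCc1ccc(O[Si](C)(C)C(C)(C)C)c(O[Si](C)(C)C(C)(C)C)c1
F2 | step 3 | (2E)-but-2-en-1-ol | C/C=C/CO
F3 | step 3 | [(2S,3S)-3-methyloxiran-2-yl]methanol | OC[C@@H]1O[C@H]1C
F4 | step 3 | (2R,3S)-2-ethenylbutane-1,3-diol | O[C@@H](C)[C@@H](CO)C=C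
F5 | step 8 | (2R,3S)-2-({[tert-butyl(diphenyl)silyl]oxy}methyl)-3-hydroxybutanal | O[C@@H](C)[C@@H](CO[Si](c1ccccc1)(c1ccccc1)C(C)(C)C)C=O
F6 | step 8 | 2-{3,4-bis[(tert-butyldimethylsilyl)oxy]phenyl}ethyl (diethoxyphosphoryl)acetate | CCOP(=O)(OCC)CC(=O)OCCc1ccc(O[Si](C)(C)C(C)(C)C)c(O[Si](C)(C)C(C)(C)C)c1
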